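The pitfall is to read lost substrate as conversion to target: in Wednesday's run, by 80.0 s, 61.1% of the substrate is gone, yet target stands at 9.4%.

the same everywhere: substrate 0.059 M

|  | acid | remark | time |
|---|---|---|---|
| Wednesday's | 0.029 mM | run made earlier |  |
| flask | 0.0590 mM |  | 12 min |

Wednesday's run (percent of the substrate charged)

| time / s | substrate / % | target / % |
|---|---|---|
| 10.0 | 84.6 | 1.2 |
| 12.0 | 81.5 | 1.9 |
| 20.0 | 71.5 | 3.7 |
| 30.0 | 63.3 | 4.2 |
| 40.0 | 55.5 | 6.1 |
| 60.0 | 45.3 | 7.6 |
| 80.0 | 38.9 | 9.4 |

(scatter of a reading: 0.5 percentage points)

- part of the substrate that has reacted at 12 min
- pH of the solution at 12 min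

- acid is the free proton; pH is minus the decimal logarithm of its molar concentration
- what has gone from substrate into another species counts as reacted, even if it can come back
- a reading or a percentage of target counts all its forms, free or not
- a reading of substrate is of its free form alone

So we reckon with a pool, the charge minus target, and ask first where free substrate ends within it. In Wednesday's run the share of the pool that is free substrate reads 0.591, 0.490 and 0.429 at 40.0 s, 60.0 s and 80.0 s. Continuing these shrinking steps as a geometric series gives an end share of 0.336, a reading with its scatter.

Next, how fast does the pool empty? The drain rate, target gained per minute as a fraction of the pool, a pseudo-first-order constant, reads 0.0610 min⁻¹ in Wednesday's run. That run stops early against the inverse of this rate, with its share still above the end value. The new flask has twice the acid. If the drain follows acid, its rate is 0.124 min⁻¹, and 12 min leaves 22.6% of the pool. Our reckoning is therefore 92.4% reacted, above the forecast.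

The forecast gives 88% (78% to 93%) reacted; for the pH it gives 4.23 (4.2 to 4.5), on the ground that “The acid acts as a catalyst and is not consumed”.

The flask gives 92.0% reacted and pH 4.22.

    substrate + target ⇌ idle adduct, settled at all times (K = 701 M⁻¹)
    substrate + acid → weak acid + acid + target (k = 2640 M⁻¹ min⁻¹)
    substrate → weak acid + target (k = 0.0427 min⁻¹)
    target ⇌ isomer of the product (K = 0.785, k = 0.116 min⁻¹)
    substrate ⇌ dormant form (K = 1.38, k = 0.821 min⁻¹)
    weak acid ⇌ conjugate base + acid, settled at all times (K = 3.20 × 10⁻⁹ M)

In the flask at 12.0 min, the forward step to the dormant form has a half-life of 0.84 min, short against the flask's 12 min. Beside substrate at 8.01% the flask then holds dormant form at 13.0% and idle adduct at 65.1%, a percentage in which each adduct counts as two, while target, with the adduct counted in as one target each, reads 42.4%.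

For this flask read at 5.0 min, the drain rate leaves 18.1% free substrate, so 81.9% reacted; the computed run gives 16.0% and 84.0%.

The numbers in the tables were generated by integration for substances that don't exist, noise included.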